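**Retrosynthetic overview**

1. The target is read as a cis-fused (10-epi) labdane, (5S,8R,9R,10R,13S). Labdane numbering is used: ring A = C1–C5, C10; ring B = C5–C10; chain C11–C15 on C9; C17 = methyl on C8. The C10 methyl, H5, H9 and the 8-OH lie on one face of ring B; ring A, the chain and C17 lie on the other.
2. C8 carbinol ⇐ hydride opening of the 8,17-epoxide ⇐ 8(17)-methylene ⇐ C8 ketone; H9 ⇐ hydrogenation of a C9=C11 alkylidene ketone from the convex face.
3. C9–C11 (together with C10–CH3) ⇐ three-component union: conjugate methylation of a (4aS)-2-octalone at C10, and capture of the resulting enolate at C9 by the C11 aldehyde of a 3-methylglutarate-derived chain that already holds C13. C11 enters at the aldehyde level; the extra oxygen and unsaturation are removed in two steps.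
4. Enabling feature: the C8 carbonyl conjugated with C9=C10 in ring B. The oxygen that ends as the tertiary alcohol makes C10 the acceptor and, after methyl transfer, C9 the enolate carbon.
5. Rings: ring A is bought with 6-methoxy-1-tetralone; ring B is its anisole ring, dearomatised (Birch) and made stereogenic at C5 by enantioselective β,γ→α,β enone isomerisation; no ring is closed in the route.

Key step: step 6

In step 5 a calibration run settles which of the two pseudo-enantiomeric cinchona amines gives the (4aS) enone; nothing else changes with that choice.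

**Route**

Step 1
Reactants: 1 methyl hydrogen (R)-3-methylglutarate [(3R)-5-methoxy-3-methyl-5-oxopentanoic acid]
Product: 2 1-tert-butyl 5-methyl (3S)-3-methylpentanedioate
Conditions: isobutene (excess), H2SO4 (cat.), CH2Cl2, sealed vessel, rt
Reagents that add atoms: isobutene (2-methylpropene), CC(C)=C
Why: Acid-catalysed addition of the carboxylic acid to isobutene (capture of the tert-butyl cation) esterifies only the free acid, so the two ends of the pseudo-symmetric C5 unit stay different (unhindered methyl ester against hindered tert-butyl ester); the stereocentre is untouched and its descriptor changes from R to S by CIP priority only.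

Step 2
Reactants: 2 1-tert-butyl 5-methyl (3S)-3-methylpentanedioate
Product: 3 tert-butyl (3S)-3-methyl-5-oxopentanoate
Conditions: i-Bu2AlH (1.05 equiv), toluene, −78 °C; MeOH, then aq potassium sodium tartrate
Reagents that add atoms: none
Why: Half-reduction of an ester with i-Bu2AlH at low temperature, in which the unhindered methyl ester forms an aluminium hemiacetal that lasts until work-up while the tert-butyl ester is too hindered to react; the β-stereocentre cannot epimerise.

Step 3
Reactants: 4 6-methoxy-1-tetralone [6-methoxy-3,4-dihydronaphthalen-1(2H)-one]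
Product: 5 6-methoxy-1,1-dimethyl-1,2,3,4-tetrahydronaphthalene
Conditions: TiCl4 (2 equiv), Me2Zn (2 equiv; gives Me2TiCl2 in the flask), CH2Cl2, −40 °C → rt
Reagents that add atoms: dimethylzinc, C[Zn]C
Why: Geminal dimethylation of a ketone with Me2TiCl2, in which methyl addition gives a titanium alkoxide that ionises to a benzylic cation stabilised by the para methoxy group, and this cation takes the second methyl group.

Step 4
Reactants: 5 6-methoxy-1,1-dimethyl-1,2,3,4-tetrahydronaphthalene
Product: 7 5,5-dimethyl-3,4,5,6,7,8-hexahydronaphthalen-2(1H)-one, via 2,5-dihydroanisole enol ether 6 (not isolated)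
Conditions: Li, NH3 (l), THF, t-BuOH, −78 → −33 °C; NH4Cl; then (CO2H)2, MeOH–H2O, rt
Reagents that add atoms: water, O
Why: Birch reduction dearomatises ring B to the 2,5-dihydroanisole (protonation at the unsubstituted ortho and meta carbons C9 and C6, the ring-fusion double bond C5=C10 being kept), and mild hydrolysis of the enol ether gives the unconjugated, achiral ketone without moving that double bond.

Step 5
Reactants: 7 5,5-dimethyl-3,4,5,6,7,8-hexahydronaphthalen-2(1H)-one
Product: 8 (4aS)-5,5-dimethyl-4,4a,5,6,7,8-hexahydronaphthalen-2(3H)-one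
Conditions: 9-amino-9-deoxy-epi-quinidine or 9-amino-9-deoxy-epi-quinine (10 mol %; whichever delivers the 4aS configuration), PhCO2H (20 mol %), toluene, 0 °C
Reagents that add atoms: none
Why: Enantioselective olefin isomerisation by primary amine–acid catalysis, the reaction type known for Birch-derived cyclohex-3-enones: the catalyst forms the dienamine and returns the proton to C4a (C5) on one enantioface before hydrolysis to the conjugated enone, which sets C5 as S.

Step 6
Reactants: 8 (4aS)-5,5-dimethyl-4,4a,5,6,7,8-hexahydronaphthalen-2(3H)-one and 3 tert-butyl (3S)-3-methyl-5-oxopentanoate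
Product: 11 tert-butyl (3S)-5-hydroxy-3-methyl-5-[(4aS,8aR)-5,5,8a-trimethyl-2-oxodecahydronaphthalen-1-yl]pentanoate (aldol adduct; epimer mixture at ring C1 and at the carbinol carbon), via lithium enolate 9 (not isolated), via chlorozinc enolate 10 (not isolated)
Conditions: CuI (1.2 equiv), MeLi (2.4 equiv), Et2O, 0 °C; 8, −20 → 0 °C; ZnCl2 (1.2 equiv, THF), −78 °C; 3 (1.3 equiv), −78 °C; aq NH4Cl
Reagents that add atoms: lithium dimethylcuprate, [Li+].C[Cu-]C (formed in the flask from methyllithium, C[Li], and CuI; it delivers the C10 methyl group)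
Why: Me2CuLi adds 1,4 to the C8=O/C9=C10 enone of ring B (copper–alkene π-complex, β-cuprio enolate of trivalent copper, reductive elimination), which forms the C10–CH3 bond and leaves the enolate regiospecifically at C8–C9; after exchange to zinc this enolate adds through a closed six-membered transition state to the C11 aldehyde of 3 and so forms the C9–C11 bond. The closest known reaction type is the three-component conjugate addition–enolate aldol trapping used for vicinal difunctionalisation of cycloalkenones. No ring is closed, since rings A and B are already present. The new quaternary centre C10 is controlled by C5: the methyl group should enter on the face of H5, because entry on the other face would be axial to ring A and 1,3-diaxial to a methyl group on C4 and because 2-octalones in general give cis-fused adducts, so the cis ring fusion (10R) should result. C9 and the carbinol carbon C11 are formed as mixtures on purpose, because both are erased in step 7 and C9 is set again in step 8, so that all four aldol diastereomers converge. The step needs 1,4- over 1,2-addition (soft cuprate), an enolate that does not equilibrate to C7 (low temperature, fast capture by the aldehyde) and attack on the aldehyde in preference to the ester (secured by the hindered tert-butyl ester).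

Step 7
Reactants: 11 tert-butyl (3S)-5-hydroxy-3-methyl-5-[(4aS,8aR)-5,5,8a-trimethyl-2-oxodecahydronaphthalen-1-yl]pentanoate
Product: 13 tert-butyl (3S)-3-methyl-5-[(4aS,8aR)-5,5,8a-trimethyl-2-oxooctahydronaphthalen-1(2H)-ylidene]pentanoate (E/Z mixture), via methanesulfonate 12 (not isolated)
Conditions: MsCl, Et3N, CH2Cl2, 0 °C; then DBU, rt
Reagents that add atoms: none
Why: Mesylation followed by E1cB elimination through the C8 enolate turns all aldol diastereomers into one alkylidene ketone (C9 and C11 become sp2), whose E/Z geometry is of no consequence for the next step.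

Step 8
Reactants: 13 tert-butyl (3S)-3-methyl-5-[(4aS,8aR)-5,5,8a-trimethyl-2-oxooctahydronaphthalen-1(2H)-ylidene]pentanoate
Product: 14 tert-butyl (3S)-3-methyl-5-[(1R,4aS,8aR)-5,5,8a-trimethyl-2-oxodecahydronaphthalen-1-yl]pentanoate
Conditions: H2 (1 atm), Pd/C, EtOAc, rt
Reagents that add atoms: none
Why: Heterogeneous hydrogenation of the exocyclic enone, in which the face of C9 that looks at ring A is screened by the axial C1 methylene on C10, so that hydrogen should arrive from the convex face (that of the C10 methyl and H5) and leave the chain equatorial on the ring A face, which sets C9 as R.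

Step 9
Reactants: 14 tert-butyl (3S)-3-methyl-5-[(1R,4aS,8aR)-5,5,8a-trimethyl-2-oxodecahydronaphthalen-1-yl]pentanoate
Product: 15 tert-butyl (3S)-3-methyl-5-[(1S,4aS,8aR)-5,5,8a-trimethyl-2-methylidenedecahydronaphthalen-1-yl]pentanoate
Conditions: Zn, CH2Br2, TiCl4, THF (reagent pre-formed at 5 °C); 14, CH2Cl2, rt
Reagents that add atoms: dibromomethane, BrCBr
Why: Takai–Lombardo methylenation, a non-basic gem-dimetallic reagent that converts hindered, enolisable ketones to methylene compounds without epimerising the α-centre C9 and leaves esters alone (the C9 descriptor changes to S by CIP priority only).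

Step 10
Reactants: 15 tert-butyl (3S)-3-methyl-5-[(1S,4aS,8aR)-5,5,8a-trimethyl-2-methylidenedecahydronaphthalen-1-yl]pentanoate
Product: 16 tert-butyl (3S)-3-methyl-5-[(1'R,2R,4a'S,8a'R)-5',5',8a'-trimethyloctahydro-1'H-spiro[oxirane-2,2'-naphthalen]-1'-yl]pentanoate (8,17-epoxide, oxygen on the face of the C10 methyl)
Conditions: mCPBA, NaHCO3, CH2Cl2, 0 °C
Reagents that add atoms: 3-chloroperbenzoic acid (mCPBA), OOC(=O)c1cccc(Cl)c1
Why: Prilezhaev epoxidation in which the peracid should approach the exocyclic methylene from the equatorial direction on the convex face, away from the axial C1 methylene of ring A (the behaviour of labdane 8(17)-enes), which places the oxygen on the face of the C10 methyl and sets C8 as R.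

Step 11
Reactants: 16 the 8,17-epoxide
Product: 17 (1R,2R,4aS,8aR)-1-[(3S)-5-hydroxy-3-methylpentyl]-2,5,5,8a-tetramethyldecahydronaphthalen-2-ol
Conditions: LiAlH4, THF, 0 °C → reflux; H2O, aq NaOH
Reagents that add atoms: none
Why: SN2 hydride opening of the epoxide at its primary carbon C17 gives the tertiary alcohol with the C8–O bond untouched (C17 becomes the methyl group), and the same reagent reduces the tert-butyl ester to the primary alcohol at C15.

Step 12
Reactants: 17 (1R,2R,4aS,8aR)-1-[(3S)-5-hydroxy-3-methylpentyl]-2,5,5,8a-tetramethyldecahydronaphthalen-2-ol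
Product: 18 (3S)-5-[(1R,2R,4aS,8aR)-2-hydroxy-2,5,5,8a-tetramethyldecahydronaphthalen-1-yl]-3-methylpentyl acetate
Conditions: Ac2O (1.2 equiv), pyridine, 0 °C → rt
Reagents that add atoms: acetic anhydride, CC(=O)OC(C)=O
Why: Acylation without a nucleophilic catalyst is selective for the primary alcohol over the hindered tertiary alcohol at C8.

**Compound list**

1 | methyl hydrogen (R)-3-methylglutarate, (3R)-5-methoxy-3-methyl-5-oxopentanoic acid | OC(=O)C[C@@H](C)CC(=O)OC | starting material
2 | 1-tert-butyl 5-methyl (3S)-3-methylpentanedioate | CC(C)(C)OC(=O)C[C@@H](C)CC(=O)OC | intermediate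
3 | tert-butyl (3S)-3-methyl-5-oxopentanoate | CC(C)(C)OC(=O)C[C@@H](C)CC=O | intermediate
4 | 6-methoxy-1-tetralone | COc1ccc2c(c1)CCCC2=O | starting material
5 | 6-methoxy-1,1-dimethyl-1,2,3,4-tetrahydronaphthalene | COc1ccc2c(c1)CCCC2(C)C | intermediate
6 | 6-methoxy-1,1-dimethyl-1,2,3,4,5,8-hexahydronaphthalene (not isolated) | COC1=CCC2=C(C1)CCCC2(C)C | intermediate
7 | 5,5-dimethyl-3,4,5,6,7,8-hexahydronaphthalen-2(1H)-one | O=C1CC2=C(CC1)C(C)(C)CCC2 | intermediate
8 | (4aS)-5,5-dimethyl-4,4a,5,6,7,8-hexahydronaphthalen-2(3H)-one | O=C1C=C2CCCC(C)(C)[C@@H]2CC1 | intermediate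
9 | lithium (4aS,8aR)-5,5,8a-trimethyl-3,4,4a,5,6,7,8,8a-octahydronaphthalen-2-olate (not isolated) | [Li]OC1=C[C@]2(C)CCCC(C)(C)[C@@H]2CC1 | intermediate
10 | chlorozinc (4aS,8aR)-5,5,8a-trimethyl-3,4,4a,5,6,7,8,8a-octahydronaphthalen-2-olate (not isolated) | Cl[Zn]OC1=C[C@]2(C)CCCC(C)(C)[C@@H]2CC1 | intermediate
11 | tert-butyl (3S)-5-hydroxy-3-methyl-5-[(4aS,8aR)-5,5,8a-trimethyl-2-oxodecahydronaphthalen-1-yl]pentanoate (epimers at ring C1 and the carbinol carbon) | CC(C)(C)OC(=O)C[C@@H](C)CC(O)C1[C@]2(C)CCCC(C)(C)[C@@H]2CCC1=O | intermediate
12 | methanesulfonate of 11 (not isolated) | CC(C)(C)OC(=O)C[C@@H](C)CC(OS(C)(=O)=O)C1[C@]2(C)CCCC(C)(C)[C@@H]2CCC1=O | intermediate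
13 | tert-butyl (3S)-3-methyl-5-[(4aS,8aR)-5,5,8a-trimethyl-2-oxooctahydronaphthalen-1(2H)-ylidene]pentanoate (E/Z mixture) | CC(C)(C)OC(=O)C[C@@H](C)CC=C1[C@]2(C)CCCC(C)(C)[C@@H]2CCC1=O | intermediate
14 | tert-butyl (3S)-3-methyl-5-[(1R,4aS,8aR)-5,5,8a-trimethyl-2-oxodecahydronaphthalen-1-yl]pentanoate | CC(C)(C)OC(=O)C[C@@H](C)CC[C@@H]1[C@]2(C)CCCC(C)(C)[C@@H]2CCC1=O | intermediate
15 | tert-butyl (3S)-3-methyl-5-[(1S,4aS,8aR)-5,5,8a-trimethyl-2-methylidenedecahydronaphthalen-1-yl]pentanoate | CC(C)(C)OC(=O)C[C@@H](C)CC[C@@H]1[C@]2(C)CCCC(C)(C)[C@@H]2CCC1=C | intermediate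
16 | tert-butyl (3S)-3-methyl-5-[(1'R,2R,4a'S,8a'R)-5',5',8a'-trimethyloctahydro-1'H-spiro[oxirane-2,2'-naphthalen]-1'-yl]pentanoate | CC(C)(C)OC(=O)C[C@@H](C)CC[C@@H]1[C@]2(C)CCCC(C)(C)[C@@H]2CC[C@]13CO3 | intermediate
17 | (1R,2R,4aS,8aR)-1-[(3S)-5-hydroxy-3-methylpentyl]-2,5,5,8a-tetramethyldecahydronaphthalen-2-ol | OCC[C@@H](C)CC[C@@H]1[C@]2(C)CCCC(C)(C)[C@@H]2CC[C@@]1(C)O | intermediate
18 | (3S)-5-[(1R,2R,4aS,8aR)-2-hydroxy-2,5,5,8a-tetramethyldecahydronaphthalen-1-yl]-3-methylpentyl acetate | CC(=O)OCC[C@@H](C)CC[C@@H]1[C@]2(C)CCCC(C)(C)[C@@H]2CC[C@@]1(C)O | target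

**Step count and risks**

Total steps: 12. Longest linear sequence: 10 (steps 3–12, from 6-methoxy-1-tetralone); the side chain takes 2 steps (steps 1–2).

Steps most likely to fail:

1. Step 5. The γ-protonation of the dienamine takes place next to the quaternary C4, so enantioface discrimination may be poor; re-formation of the dienamine from the product may erode the enantiomeric purity, and conversion may stop short because the tetrasubstituted β,γ-isomer is close in energy. The fallback sets out from 7 and comes back at 8. Compound 7 is isomerised with HCl in MeOH to the racemic conjugated enone F1. F1 is then resolved by preparative chromatography on a chiral stationary phase (amylose tris(3,5-dimethylphenylcarbamate), supercritical CO2/MeOH), and the (4aS) enantiomer is 8. The (4aR) enantiomer is racemised with NaOMe in MeOH through the achiral dienolate and returned to the column.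

2. Step 6. Methyl transfer to the fully substituted β-carbon beside the C4-bearing ring carbon may be slow. Proton transfer from the enolisable aldehyde to the enolate would return the simple methylated ketone, and the cis selectivity of the ring fusion may be eroded. The fallback sets out from 8 and comes back at 11. Conjugate addition of Me2CuLi in the presence of Me3SiCl (THF, −78 °C) gives the trimethylsilyl enol ether F2, which is isolated and purified. A Mukaiyama aldol addition of F2 to 3 with BF3·OEt2 in CH2Cl2 at −78 °C then gives 11.

3. Step 8. Hydrogen may be delivered to the ring A face of C9, or the double bond may migrate on the catalyst before it is reduced; either would give the C9 epimer. The fallback sets out from 13 and comes back at 14. Conjugate hydride reduction with [(Ph3P)CuH]6 in toluene containing H2O transfers hydride to C11, and the copper enolate is protonated at C9 in the flask under kinetic control from the convex face. No new compound is made (F0).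

**Further compounds**

F1 | step 5 | racemic 5,5-dimethyl-4,4a,5,6,7,8-hexahydronaphthalen-2(3H)-one | O=C1C=C2CCCC(C)(C)C2CC1
F2 | step 6 | trimethyl{[(4aS,8aR)-5,5,8a-trimethyl-3,4,4a,5,6,7,8,8a-octahydronaphthalen-2-yl]oxy}silane | C[Si](C)(C)OC1=C[C@]2(C)CCCC(C)(C)[C@@H]2CC1
F0 | step 8 | none | none
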